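In a one-step world, substrate meets partner, target piles up, and the share of target stays whole. The earlier teal run is not that world. Side product B stands at 2.8 % against 22.1 % target at 0.833 min, then at 15.7 % against 39.5 % at 2.50 min, so B per target climbs.

| setting | red | grey | teal | midnight | dusk | summer | dawn | spring |
|---|---|---|---|---|---|---|---|---|
| substrate | 4.5 × 10⁻⁴ M | 0.0015 M | 5.0 × 10⁻⁴ M | 5.0 × 10⁻⁴ M | 5.0 × 10⁻⁴ M | 0.0010 M | 3.0 × 10⁻⁴ M | 5.0 × 10⁻⁴ M |
| partner | 2.5 mM | 2.5 mM | 4.2 mM | 1.50 mM | 2.50 mM | 2.50 mM | 2.50 mM | 8.00 mM |
| temperature | 44 °C | 74 °C | 44 °C | 85 °C | 70 °C | 30 °C | 70 °C | 30 °C |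
| remark | run made earlier | run made earlier | run made earlier |  |  |  |  |  |
| time |  |  |  | 4.0 min | 4.0 min | 4.0 min | 4.0 min | 4.0 min |

| run | time / min | target / % | side product B / % |
|---|---|---|---|
| red | 0.833 | 15.0 | 1.7 |
| red | 1.33 | 20.4 | 4.7 |
| red | 2.50 | 29.2 | 11.7 |
| red | 4.00 | 35.2 | 20.5 |
| red | 5.00 | 36.7 | 25.0 |
| red | 10.0 | 40.0 | 43.4 |
| grey | 0.500 | 16.3 | 31.8 |
| grey | 1.00 | 15.7 | 56.2 |
| grey | 1.33 | 14.3 | 65.5 |
| grey | 2.00 | 13.0 | 76.1 |
| grey | 2.50 | 12.2 | 80.4 |
| grey | 3.00 | 11.1 | 84.0 |
| teal | 0.833 | 22.1 | 2.8 |
| teal | 2.50 | 39.5 | 15.7 |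
| teal | 5.00 | 46.5 | 28.9 |
| teal | 8.00 | 47.5 | 38.9 |
| teal | 10.0 | 47.6 | 43.9 |

(scatter of a reading: 0.5 percentage points)

- percent here means substrate units held: one side product B counts as two
- a reading or a percentage of target counts all its forms, free or not

- the flasks by share of target in all that became target or side product B, highest first, at 4.0 min (midnight / dusk / summer / dawn / spring)
- the same order at 30 min (midnight / dusk / summer / dawn / spring)
- the share of target in all that became target or side product B of the flask you put first, at 4.0 min
- the share of target in all that became target or side product B of the flask you put last, at 4.0 min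

Treat target as a rival of partner for substrate, as two comonomers compete for one chain end. Substrate then cancels from the choice, and [target]/[partner] remains.

Now count turnovers early, and hold [partner] at its charge. At the very start target grows with time, B with time squared. So B per target, call it h, equals σ times the target fraction times [substrate]/[partner] as charged. Here σ, the selectivity factor, is the rate constant of substrate on target over that of substrate on partner. The share of target is then the inverse of one plus h.

Read σ from the first teal reading: B times [partner], over target squared times [substrate], gives 4.82. The first red reading, from another charge, gives 4.20. Take σ as rough: the two values differ, and each reading is good to 0.5 percentage points. Both runs stood at 44 °C; carry σ unchanged to 30 °C as an assumption.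

Decide the charge by [substrate]/[partner]. Choose spring: its ratio is 0.0625, lower than any other recipe's. Keep its substrate at 5.0 × 10⁻⁴ M: at fixed target fraction and [partner], h rises with [substrate]. Read it at 4.0 min. If half of the substrate stands as target, my reckoning gives spring a share of 86.9 %.

The forecast, from “Hand-stepping to 4 min gives these shares”, says spring > summer > dawn > dusk > midnight at 4.0 min, spring > summer > dawn > dusk > midnight at 30 min, top 85 % and low 11 %.

The flasks give spring > summer > dawn > dusk > midnight at 4.0 min and spring > dawn > dusk > summer > midnight at 30 min, with top 82.3 % and low 21.6 %.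

    substrate + partner → target (k = 6.10 L mol⁻¹ s⁻¹, Ea = 49.0 kJ mol⁻¹)
    2 partner → side product A (k = 1.90 L mol⁻¹ s⁻¹, Ea = 40.0 kJ mol⁻¹)
    substrate + target → side product B (k = 35.0 L mol⁻¹ s⁻¹, Ea = 58.0 kJ mol⁻¹)
    crystals ⇌ target, rate k4*(cs4 - [target]) while solid is left; crystals form when [target] > cs4 (solubility = 0.250 mM, k = 0.110 s⁻¹)
    (constants at 70 °C)

At 4.00 min, spring holds 48.3 % target and 10.4 % B, with partner down to 45 % of its charge. Put that target into the rule and σ gives 87.3 %, against 82.3 % found. Now take spring with 0.0020 M of substrate, which holds 41.3 % target, all its forms counted. There σ gives 66.8 %, and the share in that flask is 69.7 %.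

(All runs are calculated with constants of no real substance, noise included.)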